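**Plan**

- Retrosynthesis: the silyl ether and the two ester C–O bonds are cut first (C6–O epoxyangelate with retention, C4–O angelate with inversion). The ring bond C4–C5 is cut next, then the furan C2–carbinol bond, which leads back to furan-3-ylmethanol and 3-methylbut-2-enal.
- Enabling feature (ring numbered from the ketone C1, C2 bearing CH2OH): the C4 carbinol sits next to the isopropyl-bearing C5, which is the homoallylic alcohol left by a carbonyl-ene reaction once isopropyl is read as hydrogenated isopropenyl. C1(=O)–C2=C3–C4 is a cis-4-oxo-2-enal, the oxidised form of a 2,3-disubstituted furan.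
- Forward: the chain is joined by C2-lithiation of the furan and addition to the enal. The furan is opened to the Z-oxo-enal, and the only carbocycle closes in the ene step. The esters are attached afterwards.
- Stereochemistry: C6 comes from a CBS reduction; C5 is relayed from C6 by 1,3-allylic strain in the ene step; C4 is set trans in the ene step and inverted by Mitsunobu angeloylation. The epoxide centres come from a Sharpless epoxidation of angelyl alcohol; the Z-angelate geometry is carried from angelic acid.
- Any enantiomeric leakage from steps 4 or 12 would appear as a separable diastereomer at step 14.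

Key step: step 7

Assumptions: in step 4 the ortho-substituted 2-furyl group is taken to act as the larger ketone substituent, so the (R)-oxazaborolidine should give the (S)-carbinol; the sense is to be checked by Mosher ester analysis of 7. Ring positions in names are numbered from the ketone carbon; descriptor changes at C5 (compound 15) and at the epoxide C2 (17 to 18) are CIP priority effects only.

**Route**

Step 1
Reactants: 1 furan-3-ylmethanol; 2 3-methylbut-2-enal
Product: 4 rac-1-[3-(hydroxymethyl)furan-2-yl]-3-methylbut-2-en-1-ol, via dilithio furanmethanol dianion 3 (not isolated)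
Conditions: n-BuLi (2.2 equiv), THF, −78 → 0 °C; then 2, −78 °C; aq NH4Cl
Reagents that add atoms: none
Why: Alkoxide-directed lithiation places the second lithium at furan C2 next to the CH2OLi arm (known behaviour of this dianion), and the furyllithium adds 1,2 to the enal; the carbinol centre is racemic at this stage.

Step 2
Reactants: 4
Product: 5 rac-1-{3-[(tert-butyldiphenylsilyloxy)methyl]furan-2-yl}-3-methylbut-2-en-1-ol
Conditions: TBDPSCl (1.05 equiv), imidazole, CH2Cl2, 0 °C
Reagents that add atoms: tert-butyl(chloro)diphenylsilane, CC(C)(C)[Si](Cl)(c1ccccc1)c1ccccc1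
Why: Selective silyl ether formation, since the bulky chlorosilane reacts much faster with the primary hydroxyl than with the secondary carbinol; TBDPS is chosen to last until the final step.

Step 3
Reactants: 5
Product: 6 1-{3-[(tert-butyldiphenylsilyloxy)methyl]furan-2-yl}-3-methylbut-2-en-1-one
Conditions: activated MnO2 (excess), CH2Cl2, rt
Reagents that add atoms: none
Why: MnO2 oxidises the allylic and furfurylic secondary alcohol under neutral conditions that spare the acid-sensitive furan and the silyl ether.

Step 4
Reactants: 6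
Product: 7 (S)-1-{3-[(tert-butyldiphenylsilyloxy)methyl]furan-2-yl}-3-methylbut-2-en-1-ol
Conditions: (R)-Me-CBS (20 mol%), catecholborane (1.5 equiv), toluene, −78 °C
Reagents that add atoms: none
Why: Corey–Bakshi–Shibata reduction with catecholborane is 1,2-selective on enones at low temperature, and with the ortho-substituted furyl group as the large substituent the (R)-catalyst should deliver the (S)-carbinol that becomes C6.

Step 5
Reactants: 7
Product: 8 (S)-tert-butyl{[2-(3-methyl-1-(triethylsilyloxy)but-2-enyl)furan-3-yl]methoxy}diphenylsilane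
Conditions: TESCl, imidazole, CH2Cl2, 0 °C
Reagents that add atoms: chlorotriethylsilane, CC[Si](Cl)(CC)CC
Why: Silylation under non-ionising, weakly basic conditions protects the doubly activated carbinol without racemisation; the TES ether is non-chelating, bulky enough for the later allylic-strain control and removable in the presence of TBDPS.

Step 6
Reactants: 8
Product: 10 (2Z,5S)-3-[(tert-butyldiphenylsilyloxy)methyl]-7-methyl-4-oxo-5-(triethylsilyloxy)octa-2,6-dienal, via furan endoperoxide 9 (not isolated)
Conditions: O2, hν (visible), methylene blue (cat.), CH2Cl2, −78 °C; then Me2S, −78 °C → rt; crude 10 passed through a short silica pad and used at once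
Reagents that add atoms: dioxygen (reacting as singlet oxygen), O=O
Why: Singlet oxygen adds [4+2] across C2/C5 of the electron-rich furan much faster than it undergoes the Schenck ene reaction with the trisubstituted alkene, and reduction of the endoperoxide by dimethyl sulfide unveils the cis-4-oxo-2-enal with the Z geometry fixed by the former ring.

Step 7
Reactants: 10
Product: 11 (4S,5R,6S)-2-[(tert-butyldiphenylsilyloxy)methyl]-4-hydroxy-5-(prop-1-en-2-yl)-6-(triethylsilyloxy)cyclohex-2-en-1-one
Conditions: Me2AlCl (1.5 equiv), CH2Cl2, −78 → −40 °C; aq Rochelle salt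
Reagents that add atoms: none
Why: Me2AlCl binds the sterically open aldehyde oxygen and the trisubstituted alkene attacks the aldehyde carbon through its proximal carbon while an allylic methyl hydrogen passes to oxygen, a type I carbonyl-ene reaction (concerted or through a short-lived tertiary cation) that forms C4–C5 and leaves an isopropenyl group. The closest known cases are the Lewis acid cyclisations of citronellal to isopulegol and of the Z-enal neral to isopiperitenol. The six-membered carbocycle closes 6-exo-trig at the carbonyl, which the Z geometry inherited from the furan makes possible; Michael-type attack at the enone β-carbon would be 5-endo-trig and the ketone cannot reach the alkene. C5 is controlled by C6: 1,3-allylic strain with the cis-methyl group keeps the C6 hydrogen in the alkene plane, so the tether adds to the face opposite the bulky OTES group and isopropenyl ends up trans to it. C4 is controlled by the s-trans enal conformation with the aluminium-bound oxygen pseudo-equatorial in the chair-like transition state, which places the hydroxyl trans to isopropenyl. The step needs the Z-alkene to stay intact and the aldehyde, not the ketone, to be activated, which low temperature, the non-chelating silyl ether and the accessibility of the aldehyde should secure.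

Step 8
Reactants: 11
Product: 12 (4S,5R,6S)-2-[(tert-butyldiphenylsilyloxy)methyl]-4-hydroxy-5-isopropyl-6-(triethylsilyloxy)cyclohex-2-en-1-one
Conditions: H2 (1 atm), RhCl(PPh3)3 (5 mol%), benzene, rt
Reagents that add atoms: none
Why: Wilkinson's catalyst hydrogenates the unhindered 1,1-disubstituted alkene and leaves the trisubstituted conjugated enone alone, as in the reduction of carvone to carvotanacetone; no stereocentre is formed.

Step 9
Reactants: 12; 13 angelic acid ((Z)-2-methylbut-2-enoic acid)
Product: 14 (4R,5R,6S)-4-angeloyloxy-2-[(tert-butyldiphenylsilyloxy)methyl]-5-isopropyl-6-(triethylsilyloxy)cyclohex-2-en-1-one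
Conditions: PPh3, DIAD, toluene, 0 °C → rt
Reagents that add atoms: none
Why: Mitsunobu esterification displaces the equatorial allylic oxyphosphonium by angelate in SN2 fashion and so inverts C4 to the 4,5-cis configuration; anti-periplanar elimination is disfavoured because the C5 hydrogen is axial while the leaving group is equatorial, and the neutral conditions should preserve the Z-angeloyl geometry.

Step 10
Reactants: 14
Product: 15 (4R,5S,6S)-4-angeloyloxy-2-[(tert-butyldiphenylsilyloxy)methyl]-6-hydroxy-5-isopropylcyclohex-2-en-1-one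
Conditions: HF·pyridine, pyridine, THF, 0 °C
Reagents that add atoms: none
Why: Graded silyl ether lability: buffered HF·pyridine cleaves the secondary TES ether far faster than the TBDPS ether and leaves the allylic ester untouched.

Step 11
Reactants: 13
Product: 16 (Z)-2-methylbut-2-en-1-ol
Conditions: LiAlH4, Et2O, 0 °C → rt
Reagents that add atoms: none
Why: Hydride reduction of the carboxylic acid gives the allylic alcohol without touching the trisubstituted alkene or its Z geometry.

Step 12
Reactants: 16
Product: 17 [(2S,3R)-2,3-dimethyloxiran-2-yl]methanol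
Conditions: Ti(OiPr)4 (10 mol%), L-(+)-DIPT (12 mol%), TBHP, 4 Å MS, CH2Cl2, −20 °C; non-aqueous work-up
Reagents that add atoms: tert-butyl hydroperoxide, CC(C)(C)OO
Why: Sharpless asymmetric epoxidation, in which the L-(+)-tartrate delivers oxygen to the face that gives 2S in primary allylic alcohols, while the Z geometry fixes the cis relationship of the C3 methyl and CH2OH (3R).

Step 13
Reactants: 17
Product: 18 (2R,3R)-2,3-dimethyloxirane-2-carboxylic acid
Conditions: TEMPO (cat.), PhI(OAc)2 (2.2 equiv), MeCN/H2O (1:1), 0 °C → rt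
Reagents that add atoms: water, O
Why: Oxoammonium oxidation takes the primary alcohol through the aldehyde hydrate to the acid under near-neutral conditions that leave the epoxide intact and touch no stereocentre.

Step 14
Reactants: 15; 18
Product: 20 (4R,5R,6S)-4-angeloyloxy-2-[(tert-butyldiphenylsilyloxy)methyl]-6-[(2R,3R)-2,3-dimethyloxirane-2-carbonyloxy]-5-isopropylcyclohex-2-en-1-one, via mixed anhydride 19 (not isolated)
Conditions: 18, 2,4,6-trichlorobenzoyl chloride, Et3N, toluene, rt; then 15, DMAP, 0 °C → rt
Reagents that add atoms: none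
Why: Yamaguchi esterification activates the hindered α-quaternary acid as its mixed anhydride and DMAP transfers the acyl group to the equatorial α-ketol hydroxyl with retention at every stereocentre; short reaction time at or below rt limits acyloin isomerisation.

Step 15
Reactants: 20
Product: 21 (4R,5R,6S)-4-angeloyloxy-6-[(2R,3R)-2,3-dimethyloxirane-2-carbonyloxy]-2-(hydroxymethyl)-5-isopropylcyclohex-2-en-1-one (CNP0293054.1)
Conditions: TBAF, AcOH (1:1), THF, 0 °C → rt
Reagents that add atoms: none
Why: Acetic acid-buffered fluoride cleaves the Si–O bond without the basicity that would endanger the α-acyloxy ketone and the esters and without the acidity that would open the epoxide.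

**Compound list**

1 | furan-3-ylmethanol | OCc1ccoc1 | starting material
2 | 3-methylbut-2-enal | CC(C)=CC=O | starting material
3 | 2-lithio-3-(lithiooxymethyl)furan | [Li]OCc1ccoc1[Li] | intermediate
4 | rac-1-[3-(hydroxymethyl)furan-2-yl]-3-methylbut-2-en-1-ol | CC(C)=CC(O)c1occc1CO | intermediate
5 | rac-1-{3-[(tert-butyldiphenylsilyloxy)methyl]furan-2-yl}-3-methylbut-2-en-1-ol | CC(C)=CC(O)c1occc1CO[Si](c1ccccc1)(c1ccccc1)C(C)(C)C | intermediate
6 | 1-{3-[(tert-butyldiphenylsilyloxy)methyl]furan-2-yl}-3-methylbut-2-en-1-one | CC(C)=CC(=O)c1occc1CO[Si](c1ccccc1)(c1ccccc1)C(C)(C)C | intermediate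
7 | (S)-1-{3-[(tert-butyldiphenylsilyloxy)methyl]furan-2-yl}-3-methylbut-2-en-1-ol | CC(C)=C[C@H](O)c1occc1CO[Si](c1ccccc1)(c1ccccc1)C(C)(C)C | intermediate
8 | (S)-tert-butyl{[2-(3-methyl-1-(triethylsilyloxy)but-2-enyl)furan-3-yl]methoxy}diphenylsilane | CC(C)=C[C@H](O[Si](CC)(CC)CC)c1occc1CO[Si](c1ccccc1)(c1ccccc1)C(C)(C)C | intermediate
9 | 6-[(tert-butyldiphenylsilyloxy)methyl]-1-[(1S)-3-methyl-1-(triethylsilyloxy)but-2-enyl]-2,3,7-trioxabicyclo[2.2.1]hept-5-ene (bridgehead diastereomers) | CC(C)=C[C@H](O[Si](CC)(CC)CC)C12OOC(O1)C=C2CO[Si](c1ccccc1)(c1ccccc1)C(C)(C)C | intermediate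
10 | (2Z,5S)-3-[(tert-butyldiphenylsilyloxy)methyl]-7-methyl-4-oxo-5-(triethylsilyloxy)octa-2,6-dienal | O=C/C=C(CO[Si](c1ccccc1)(c1ccccc1)C(C)(C)C)\C(=O)[C@@H](O[Si](CC)(CC)CC)C=C(C)C | intermediate
11 | (4S,5R,6S)-2-[(tert-butyldiphenylsilyloxy)methyl]-4-hydroxy-5-(prop-1-en-2-yl)-6-(triethylsilyloxy)cyclohex-2-en-1-one | C=C(C)[C@@H]1[C@@H](O)C=C(CO[Si](c2ccccc2)(c2ccccc2)C(C)(C)C)C(=O)[C@H]1O[Si](CC)(CC)CC | intermediate
12 | (4S,5R,6S)-2-[(tert-butyldiphenylsilyloxy)methyl]-4-hydroxy-5-isopropyl-6-(triethylsilyloxy)cyclohex-2-en-1-one | CC(C)[C@@H]1[C@@H](O)C=C(CO[Si](c2ccccc2)(c2ccccc2)C(C)(C)C)C(=O)[C@H]1O[Si](CC)(CC)CC | intermediate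
13 | angelic acid, (Z)-2-methylbut-2-enoic acid | C/C=C(/C)C(=O)O | starting material
14 | (4R,5R,6S)-4-angeloyloxy-2-[(tert-butyldiphenylsilyloxy)methyl]-5-isopropyl-6-(triethylsilyloxy)cyclohex-2-en-1-one | C/C=C(/C)C(=O)O[C@@H]1C=C(CO[Si](c2ccccc2)(c2ccccc2)C(C)(C)C)C(=O)[C@@H](O[Si](CC)(CC)CC)[C@@H]1C(C)C | intermediate
15 | (4R,5S,6S)-4-angeloyloxy-2-[(tert-butyldiphenylsilyloxy)methyl]-6-hydroxy-5-isopropylcyclohex-2-en-1-one | C/C=C(/C)C(=O)O[C@@H]1C=C(CO[Si](c2ccccc2)(c2ccccc2)C(C)(C)C)C(=O)[C@@H](O)[C@@H]1C(C)C | intermediate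
16 | (Z)-2-methylbut-2-en-1-ol | C/C=C(/C)CO | intermediate
17 | [(2S,3R)-2,3-dimethyloxiran-2-yl]methanol | OC[C@]1(C)O[C@@H]1C | intermediate
18 | (2R,3R)-2,3-dimethyloxirane-2-carboxylic acid | OC(=O)[C@]1(C)O[C@@H]1C | intermediate
19 | (2R,3R)-2,3-dimethyloxirane-2-carboxylic 2,4,6-trichlorobenzoic anhydride | O=C(OC(=O)[C@]1(C)O[C@@H]1C)c1c(Cl)cc(Cl)cc1Cl | intermediate
20 | (4R,5R,6S)-4-angeloyloxy-2-[(tert-butyldiphenylsilyloxy)methyl]-6-[(2R,3R)-2,3-dimethyloxirane-2-carbonyloxy]-5-isopropylcyclohex-2-en-1-one | C/C=C(/C)C(=O)O[C@@H]1C=C(CO[Si](c2ccccc2)(c2ccccc2)C(C)(C)C)C(=O)[C@@H](OC(=O)[C@]2(C)O[C@@H]2C)[C@@H]1C(C)C | intermediate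
21 | (4R,5R,6S)-4-angeloyloxy-6-[(2R,3R)-2,3-dimethyloxirane-2-carbonyloxy]-2-(hydroxymethyl)-5-isopropylcyclohex-2-en-1-one | C/C=C(/C)C(=O)O[C@@H]1C=C(CO)C(=O)[C@@H](OC(=O)[C@]2(C)O[C@@H]2C)[C@@H]1C(C)C | target

**Step count**

Total steps: 15. Longest linear sequence: 12 (steps 1–10, 14, 15); the epoxy acid branch (steps 11–13) joins at step 14.

**Steps most likely to fail**

Step 7. Hydrogen transfer may lag behind C–C bond formation, so that a tertiary cation partitions between alkene isomers, chloride capture and C4 epimers, while the Lewis acid slowly isomerises the Z-oxo-enal. The fallback makes the cationic course the intended one. It sets out from 10, which is cyclised as a halo-Prins reaction (SnCl4, CH2Cl2, −78 °C). The same chair-like closure forms C4–C5 and chloride quenches the cation, giving (4S,5R,6S)-2-[(tert-butyldiphenylsilyloxy)methyl]-5-(2-chloropropan-2-yl)-4-hydroxy-6-(triethylsilyloxy)cyclohex-2-en-1-one F1. Radical dechlorination (Bu3SnH, AIBN, toluene, 80 °C) then gives the isopropyl compound directly, and the route is rejoined at 12, without the hydrogenation step.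

Step 4. Enantiofacial discrimination may be poor or reversed because both ketone substituents are unsaturated and of similar size. The fallback is a resolution that sets out from racemic 5. Esterification with (S)-O-methylmandelic acid (DCC, DMAP, CH2Cl2, 0 °C) gives two diastereomeric esters that are separated by chromatography on base-washed silica. These are (S)-1-{3-[(tert-butyldiphenylsilyloxy)methyl]furan-2-yl}-3-methylbut-2-enyl (S)-2-methoxy-2-phenylacetate F2 and its carbinol epimer (R)-1-{3-[(tert-butyldiphenylsilyloxy)methyl]furan-2-yl}-3-methylbut-2-enyl (S)-2-methoxy-2-phenylacetate F3, which is set aside. Methanolysis of F2 (K2CO3, MeOH, 0 °C) returns to the route at 7.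

Step 9. Activation of the hindered allylic carbinol may be slow, with elimination or low conversion because angelic acid is a weak Mitsunobu acid, and the angeloyl group may isomerise towards tiglate. The fallback separates inversion from angeloylation and sets out from 12. Mitsunobu reaction with 4-nitrobenzoic acid (PPh3, DIAD, toluene) gives the inverted ester (4R,5R,6S)-2-[(tert-butyldiphenylsilyloxy)methyl]-5-isopropyl-4-(4-nitrobenzoyloxy)-6-(triethylsilyloxy)cyclohex-2-en-1-one F4. Brief methanolysis (K2CO3, MeOH, 0 °C) frees the 4,5-cis alcohol (4R,5R,6S)-2-[(tert-butyldiphenylsilyloxy)methyl]-4-hydroxy-5-isopropyl-6-(triethylsilyloxy)cyclohex-2-en-1-one F5. This is acylated with retention by angelic 2,4,6-trichlorobenzoic anhydride F6, preformed from 13, 2,4,6-trichlorobenzoyl chloride and Et3N in toluene and heated with the alcohol without DMAP, which returns to the route at 14. Any 4,5-cis alcohol that step 7 forms as a minor product is, after step 8, the same alcohol and can be added at this point.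

**Further compounds**

F1 | step 7 | (4S,5R,6S)-2-[(tert-butyldiphenylsilyloxy)methyl]-5-(2-chloropropan-2-yl)-4-hydroxy-6-(triethylsilyloxy)cyclohex-2-en-1-one | CC(C)(Cl)[C@@H]1[C@@H](O)C=C(CO[Si](c2ccccc2)(c2ccccc2)C(C)(C)C)C(=O)[C@H]1O[Si](CC)(CC)CC
F2 | step 4 | (S)-1-{3-[(tert-butyldiphenylsilyloxy)methyl]furan-2-yl}-3-methylbut-2-enyl (S)-2-methoxy-2-phenylacetate | CC(C)=C[C@H](OC(=O)[C@@H](OC)c1ccccc1)c1occc1CO[Si](c1ccccc1)(c1ccccc1)C(C)(C)C
F3 | step 4 | (R)-1-{3-[(tert-butyldiphenylsilyloxy)methyl]furan-2-yl}-3-methylbut-2-enyl (S)-2-methoxy-2-phenylacetate | CC(C)=C[C@@H](OC(=O)[C@@H](OC)c1ccccc1)c1occc1CO[Si](c1ccccc1)(c1ccccc1)C(C)(C)C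
F4 | step 9 | (4R,5R,6S)-2-[(tert-butyldiphenylsilyloxy)methyl]-5-isopropyl-4-(4-nitrobenzoyloxy)-6-(triethylsilyloxy)cyclohex-2-en-1-one | O=C(O[C@@H]1C=C(CO[Si](c2ccccc2)(c2ccccc2)C(C)(C)C)C(=O)[C@@H](O[Si](CC)(CC)CC)[C@@H]1C(C)C)c1ccc(cc1)[N+](=O)[O-]
F5 | step 9 | (4R,5R,6S)-2-[(tert-butyldiphenylsilyloxy)methyl]-4-hydroxy-5-isopropyl-6-(triethylsilyloxy)cyclohex-2-en-1-one | O[C@@H]1C=C(CO[Si](c2ccccc2)(c2ccccc2)C(C)(C)C)C(=O)[C@@H](O[Si](CC)(CC)CC)[C@@H]1C(C)C
F6 | step 9 | (Z)-2-methylbut-2-enoic 2,4,6-trichlorobenzoic anhydride | C/C=C(/C)C(=O)OC(=O)c1c(Cl)cc(Cl)cc1Cl
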